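**Retrosynthetic overview**
1. Target 24 ⇐ 23 ⇐ 22: methanolic HCl (C15 esterification and desilylation) and reduction of the C17 ester to the allylic alcohol.
2. Key step: 22 ⇐ acyclic acetate 21 by one iron-hydride HAT radical cascade that forms C4–C5 (ring A) and then C9–C10 (ring B); loss of acetate leaves the C7=C8 alkene, and the C3 silyl ether controls C5, C9 and C10.
3. 21 ⇐ aldehyde 17 + ynoate 6 by cis-hydroalumination/aldol (C7–C8 bond, Z-alkene) with acetylation in the same flask.
4. 17 ⇐ pent-4-ynoic acid + 2-bromopropene + oxirane (CBS reduction sets C3; zirconium-catalysed carboalumination sets the E-alkene and C20).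
5. 6 ⇐ (R)-β-butyrolactone + but-3-enylmagnesium bromide (C13 by SN2 inversion), then ozonolysis, alkyne homologation and methoxycarbonylation.

Assumption: atom labels C1–C20 follow labdane numbering (ring A C1–C5/C10, ring B C5–C10, C17 on C8, side chain C11–C16); one-carbon donors (CO, MeOH, Me3Al, the Ohira–Bestmann reagent) are treated as reagents.

**Step 1**
Reactants: 1 (R)-β-butyrolactone [(4R)-4-methyloxetan-2-one]; 2 but-3-en-1-ylmagnesium bromide
Product: 3 (R)-3-methylhept-6-enoic acid
Conditions: CuBr·SMe2 (5 mol%), THF/Me2S, −30 → 0 °C; aq. HCl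
Reagents that add atoms: none
Why: Copper-catalysed SN2 ring opening of the β-lactone at the methyl-bearing carbon (alkyl–oxygen cleavage, Fujisawa–Sato type) proceeds with inversion, so the (R)-lactone gives the (R)-acid and fixes C13.

**Step 2**
Reactants: 3 (R)-3-methylhept-6-enoic acid
Product: 4 (R)-3-methyl-6-oxohexanoic acid
Conditions: O3, CH2Cl2/MeOH, −78 °C; then Me2S, −78 °C → rt
Reagents that add atoms: ozone ([O-][O+]=O)
Why: Ozonolysis with reductive work-up cleaves the only alkene to the aldehyde (C9), and the β-methyl stereocentre is not enolisable.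

**Step 3**
Reactants: 4 (R)-3-methyl-6-oxohexanoic acid
Product: 5 (R)-3-methylhept-6-ynoic acid
Conditions: dimethyl (1-diazo-2-oxopropyl)phosphonate (1.3 equiv), K2CO3 (3 equiv), MeOH, 0 °C → rt; acidify to pH 3
Reagents that add atoms: dimethyl (1-diazo-2-oxopropyl)phosphonate, Ohira–Bestmann reagent (CC(=O)C(=[N+]=[N-])P(=O)(OC)OC)
Why: Seyferth–Gilbert homologation with the Ohira–Bestmann reagent converts the aldehyde into the terminal alkyne (C9≡C8) under mild carbonate conditions while the acid rides as its carboxylate.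

**Step 4**
Reactants: 5 (R)-3-methylhept-6-ynoic acid
Product: 6 (R)-8-methoxy-3-methyl-8-oxooct-6-ynoic acid
Conditions: PdCl2 (5 mol%), CuCl2 (2.2 equiv), NaOAc (2.2 equiv), CO (1 atm), MeOH, rt
Reagents that add atoms: carbon monoxide ([C-]#[O+]); methanol (CO)
Why: Tsuji oxidative alkoxycarbonylation (alkynylpalladium, CO insertion, methanolysis, CuCl2 re-oxidising zerovalent palladium) installs C17 as the ynoate under buffered conditions that leave the saturated acid unesterified.

**Step 5**
Reactants: 7 pent-4-ynoic acid; 8 2-bromopropene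
Product: 10 2-methylhept-1-en-6-yn-3-one, via isopropenyllithium 9 (not isolated)
Conditions: 8 (3.3 equiv), Li metal, Et2O, 0 °C; then 7, THF, −78 → 0 °C; inverse quench into cold 1 M HCl
Reagents that add atoms: none
Why: Organolithium addition to a lithium carboxylate (Gilman–Jorgenson ketone synthesis) stops at the dilithio gem-diolate, which releases the isopropenyl ketone only on the inverse acidic quench, two further equivalents of 9 being consumed by the CO2H and alkyne C–H protons.

**Step 6**
Reactants: 10 2-methylhept-1-en-6-yn-3-one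
Product: 11 (R)-2-methylhept-1-en-6-yn-3-ol
Conditions: (S)-2-methyl-CBS-oxazaborolidine [(S)-1-methyl-3,3-diphenyltetrahydro-1H,3H-pyrrolo[1,2-c][1,3,2]oxazaborole] (0.2 equiv), catecholborane (1.5 equiv), toluene, −78 °C; MeOH, then aq. NaOH
Reagents that add atoms: none
Why: Corey–Bakshi–Shibata reduction in which the α-methylvinyl group acts as the large substituent, so the (S)-catalyst gives the (R)-carbinol (C3, the sole controller of the ring stereocentres), and catecholborane at −78 °C does not hydroborate the alkyne.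

**Step 7**
Reactants: 11 (R)-2-methylhept-1-en-6-yn-3-ol
Product: 12 (R)-triethyl[(2-methylhept-1-en-6-yn-3-yl)oxy]silane
Conditions: Et3SiCl, imidazole, DMF, 0 °C → rt
Reagents that add atoms: chlorotriethylsilane (CC[Si](Cl)(CC)CC)
Why: Standard silylation gives an ether that survives the organoaluminium, oxidation and radical steps, acts as a bulky pseudo-equatorial group in the cyclisation and is removed by the mild acid of the last step.

**Step 8**
Reactants: 12 (R)-triethyl[(2-methylhept-1-en-6-yn-3-yl)oxy]silane; 13 oxirane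
Product: 16 (3E,7R)-4,8-dimethyl-7-(triethylsilyloxy)nona-3,8-dien-1-ol, via alkenyldimethylalane 14 (not isolated), via lithium alkenylaluminate 15 (not isolated)
Conditions: Me3Al (2.5 equiv), Cp2ZrCl2 (0.25 equiv), CH2Cl2, 0 °C → rt; volatiles removed; n-BuLi (1.0 equiv), hexane, 0 °C; 13 (3 equiv), THF, −30 → 0 °C; aq. potassium sodium tartrate
Reagents that add atoms: trimethylaluminium (C[Al](C)C)
Why: Negishi zirconium-catalysed syn-carboalumination puts the methyl (C20) on the internal and aluminium on the terminal alkyne carbon (E ≥ 98%), the derived alanate opens oxirane with retention of alkene geometry, and the 1,1-disubstituted alkene is inert.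

**Step 9**
Reactants: 16 (3E,7R)-4,8-dimethyl-7-(triethylsilyloxy)nona-3,8-dien-1-ol
Product: 17 (3E,7R)-4,8-dimethyl-7-(triethylsilyloxy)nona-3,8-dienal
Conditions: Dess–Martin periodinane (1.2 equiv), NaHCO3, CH2Cl2, 0 °C, 30 min; used crude
Reagents that add atoms: none
Why: Buffered Dess–Martin oxidation gives the β,γ-unsaturated aldehyde (C7) without acid or base that would move the alkene into conjugation.

**Step 10**
Reactants: 6 (R)-8-methoxy-3-methyl-8-oxooct-6-ynoic acid; 17 (3E,7R)-4,8-dimethyl-7-(triethylsilyloxy)nona-3,8-dienal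
Product: 21 (3R,6Z,10E,14R)-8-acetoxy-7-(methoxycarbonyl)-3,11,15-trimethyl-14-(triethylsilyloxy)hexadeca-6,10,15-trienoic acid (both C8 epimers), via vinylalane 18 (not isolated), via aluminium alkoxide 19 (not isolated), via mixed anhydride 20 (not isolated)
Conditions: 6 (1.2 equiv), i-Bu2AlH (2.5 equiv), HMPA (3 equiv), THF, 0 °C, 1 h; then 17, 0 °C → rt; then pyridine, 4-(dimethylamino)pyridine, Ac2O (5 equiv), 0 °C → rt; aq. NaHCO3 (1 h), then pH 4
Reagents that add atoms: acetic anhydride (CC(=O)OC(C)=O)
Why: Tsuda/Ramachandran vinylalumination–aldol in which i-Bu2AlH·HMPA adds H and Al cis across the ynoate (H to the β-carbon) so the side chain lies cis to CO2Me, the α-alumino acrylate adds to the aldehyde with retention to form the C7–C8 bond as the (Z)-α-alkylidene-β-hydroxy ester, and acetylation in the flask gives the allylic acetate whose carbinol epimers converge in step 11.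

**Step 11**
Reactants: 21 (3R,6Z,10E,14R)-8-acetoxy-7-(methoxycarbonyl)-3,11,15-trimethyl-14-(triethylsilyloxy)hexadeca-6,10,15-trienoic acid
Product: 22 (3R)-5-[(1S,4aS,6R,8aR)-2-(methoxycarbonyl)-5,5,8a-trimethyl-6-(triethylsilyloxy)-1,4,4a,5,6,7,8,8a-octahydronaphthalen-1-yl]-3-methylpentanoic acid (ring centres arranged as in the target)
Conditions: Fe(acac)3 (0.5 equiv), PhSiH3 (2.5 equiv), EtOH/(CH2OH)2 5:1, 0.01 M, 60 °C, Ar
Reagents that add atoms: none
Why: Proposed new method: the iron hydride transfers H• to the CH2 terminus of the isopropenyl group (the most accessible electron-rich alkene) to give the tertiary C4 radical, which closes 6-endo onto the E-trisubstituted alkene (C4–C5, ring A) and then 6-endo in a Giese sense onto the β-carbon of the Z-enoate (C9–C10, ring B); divalent iron reduces the resulting α-ester radical to the enolate, which expels the β-acetate (E1cB) to leave the C7=C8 enoate; an all-chair transition state with the silyl ether pseudo-equatorial sets C5–H anti to the C10 methyl (trans-decalin) with the silyl ether cis to that methyl, and the Z-alkene places the side chain equatorial at C9; the closest known reaction types are iron-hydride HAT-initiated radical polyene bicyclisations terminated by Giese addition (Mukaiyama/Baran-type reductive olefin coupling) and radical addition–acetate elimination on Morita–Baylis–Hillman acetates.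

**Step 12**
Reactants: 22 (bicyclic C17 methyl ester, C15 acid, 3-silyl ether)
Product: 23 (3R)-5-[(1S,4aS,6R,8aS)-2-(hydroxymethyl)-5,5,8a-trimethyl-6-(triethylsilyloxy)-1,4,4a,5,6,7,8,8a-octahydronaphthalen-1-yl]-3-methylpentanoic acid
Conditions: i-Bu2AlH (3.5 equiv), THF, −78 → −40 °C; aq. potassium sodium tartrate, then citric acid to pH 4
Reagents that add atoms: none
Why: i-Bu2AlH 1,2-reduction of the conjugated methyl ester gives the allylic alcohol, the first equivalent having converted CO2H into an aluminium carboxylate that is not reduced at low temperature, and no stereocentre is touched.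

**Step 13**
Reactants: 23 (C17 allylic alcohol, C15 acid, 3-silyl ether)
Product: 24 methyl (3R)-5-[(1S,4aS,6R,8aS)-6-hydroxy-2-(hydroxymethyl)-5,5,8a-trimethyl-1,4,4a,5,6,7,8,8a-octahydronaphthalen-1-yl]-3-methylpentanoate (target)
Conditions: HCl (0.1 M in MeOH), 0 °C → rt, 6 h; NaHCO3
Reagents that add atoms: methanol (CO)
Why: Dilute methanolic HCl effects Fischer esterification of the unhindered C15 acid and cleaves the triethylsilyl ether in the same flask, conditions that the primary allylic alcohol and the trisubstituted alkene tolerate.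

**Compound list**
1 | (R)-β-butyrolactone, (4R)-4-methyloxetan-2-one | C[C@@H]1CC(=O)O1 | starting material
2 | but-3-en-1-ylmagnesium bromide | C=CCC[Mg]Br | starting material
3 | (R)-3-methylhept-6-enoic acid | C=CCC[C@@H](C)CC(=O)O | intermediate
4 | (R)-3-methyl-6-oxohexanoic acid | O=CCC[C@@H](C)CC(=O)O | intermediate
5 | (R)-3-methylhept-6-ynoic acid | C#CCC[C@@H](C)CC(=O)O | intermediate
6 | (R)-8-methoxy-3-methyl-8-oxooct-6-ynoic acid | COC(=O)C#CCC[C@@H](C)CC(=O)O | intermediate
7 | pent-4-ynoic acid | C#CCCC(=O)O | starting material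
8 | 2-bromopropene | CC(Br)=C | starting material
9 | isopropenyllithium (prop-1-en-2-yllithium) | [Li]C(C)=C | intermediate (not isolated)
10 | 2-methylhept-1-en-6-yn-3-one | C=C(C)C(=O)CCC#C | intermediate
11 | (R)-2-methylhept-1-en-6-yn-3-ol | C=C(C)[C@H](O)CCC#C | intermediate
12 | (R)-triethyl[(2-methylhept-1-en-6-yn-3-yl)oxy]silane | C=C(C)[C@H](O[Si](CC)(CC)CC)CCC#C | intermediate
13 | oxirane | C1CO1 | starting material
14 | dimethyl[(1E,5R)-2,6-dimethyl-5-(triethylsilyloxy)hepta-1,6-dien-1-yl]alane | C=C(C)[C@H](O[Si](CC)(CC)CC)CC/C(C)=C/[Al](C)C | intermediate (not isolated)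
15 | lithium butyl(dimethyl)[(1E,5R)-2,6-dimethyl-5-(triethylsilyloxy)hepta-1,6-dien-1-yl]aluminate | [Li+].C=C(C)[C@H](O[Si](CC)(CC)CC)CC/C(C)=C/[Al-](C)(C)CCCC | intermediate (not isolated)
16 | (3E,7R)-4,8-dimethyl-7-(triethylsilyloxy)nona-3,8-dien-1-ol | C=C(C)[C@H](O[Si](CC)(CC)CC)CC/C(C)=C/CCO | intermediate
17 | (3E,7R)-4,8-dimethyl-7-(triethylsilyloxy)nona-3,8-dienal | C=C(C)[C@H](O[Si](CC)(CC)CC)CC/C(C)=C/CC=O | intermediate
18 | diisobutylaluminium (R,E)-7-(diisobutylalumanyl)-8-methoxy-3-methyl-8-oxooct-6-enoate (Al and vinylic H cis; side chain cis to CO2Me) | COC(=O)/C([Al](CC(C)C)CC(C)C)=C\CC[C@@H](C)CC(=O)O[Al](CC(C)C)CC(C)C | intermediate (not isolated)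
19 | bis(diisobutylaluminium) alkoxide/carboxylate of the aldol adduct of 18 and 17 | C=C(C)[C@H](O[Si](CC)(CC)CC)CC/C(C)=C/CC(O[Al](CC(C)C)CC(C)C)/C(C(=O)OC)=C/CC[C@@H](C)CC(=O)O[Al](CC(C)C)CC(C)C | intermediate (not isolated)
20 | acetic mixed anhydride of 21 | C=C(C)[C@H](O[Si](CC)(CC)CC)CC/C(C)=C/CC(OC(C)=O)/C(C(=O)OC)=C/CC[C@@H](C)CC(=O)OC(C)=O | intermediate (not isolated)
21 | (3R,6Z,10E,14R)-8-acetoxy-7-(methoxycarbonyl)-3,11,15-trimethyl-14-(triethylsilyloxy)hexadeca-6,10,15-trienoic acid (both C8 epimers) | C=C(C)[C@H](O[Si](CC)(CC)CC)CC/C(C)=C/CC(OC(C)=O)/C(C(=O)OC)=C/CC[C@@H](C)CC(=O)O | intermediate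
22 | (3R)-5-[(1S,4aS,6R,8aR)-2-(methoxycarbonyl)-5,5,8a-trimethyl-6-(triethylsilyloxy)-1,4,4a,5,6,7,8,8a-octahydronaphthalen-1-yl]-3-methylpentanoic acid | OC(=O)C[C@H](C)CC[C@@H]1C(C(=O)OC)=CC[C@@H]2C(C)(C)[C@H](O[Si](CC)(CC)CC)CC[C@@]12C | intermediate
23 | (3R)-5-[(1S,4aS,6R,8aS)-2-(hydroxymethyl)-5,5,8a-trimethyl-6-(triethylsilyloxy)-1,4,4a,5,6,7,8,8a-octahydronaphthalen-1-yl]-3-methylpentanoic acid | OC(=O)C[C@H](C)CC[C@@H]1C(CO)=CC[C@@H]2C(C)(C)[C@H](O[Si](CC)(CC)CC)CC[C@@]12C | intermediate
24 | methyl (3R)-5-[(1S,4aS,6R,8aS)-6-hydroxy-2-(hydroxymethyl)-5,5,8a-trimethyl-1,4,4a,5,6,7,8,8a-octahydronaphthalen-1-yl]-3-methylpentanoate | COC(=O)C[C@H](C)CC[C@@H]1C(CO)=CC[C@@H]2C(C)(C)[C@H](O)CC[C@@]12C | target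

**Step count**
Total steps: 13. Longest linear sequence: 9 steps (steps 5–13, from pent-4-ynoic acid); the ynoate branch is 4 steps (steps 1–4) and joins at step 10.

**Three steps most likely to fail**

Step 11 (radical cascade). Risks are reduction of the C4 radical by the metal hydride before it cyclises, HAT to the trisubstituted alkene, and only moderate facial control by the silyl ether. The fallback sets out from 21 and returns at 22, and generates the same radical without any hydride source. Mukaiyama hydration of the isopropenyl group of 21 (Co(acac)2, PhSiH3, O2, i-PrOH) gives the tertiary alcohol F1. Methyl chlorooxoacetate with 4-(dimethylamino)pyridine gives the tertiary methyl oxalate F2, and CsOH (2 equiv) gives the dicaesium oxalate/carboxylate salt F3. Visible-light photoredox decarboxylation (Ir[dF(CF3)ppy]2(dtbbpy)PF6, blue LEDs, DME/DMF/H2O) then forms the C4 radical. The same two 6-endo closures follow, the reduced photocatalyst turns the α-ester radical into the enolate, and acetate loss gives 22.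

Step 10 (vinylalumination–aldol). Risks are isomerisation of the vinylalane through the allenoate to the wrong alkene geometry, the free acid, and the isomerisation-prone aldehyde. The fallback sets out from 4 and 17 and returns at 21, so steps 3 and 4 drop out; it fixes the geometry by olefination instead of hydroalumination. Horner–Wadsworth–Emmons reaction of 4 with methyl bromo[bis(2,2,2-trifluoroethoxy)phosphoryl]acetate (t-BuOK, 18-crown-6, THF, −78 °C) gives (R,E)-7-bromo-8-methoxy-3-methyl-8-oxooct-6-enoic acid F4, with the side chain cis to CO2Me. Nozaki–Hiyama–Kishi coupling of its sodium salt with 17 (CrCl2, NiCl2 cat., DMF) gives the hydroxy ester F5 with retention of alkene geometry. Ac2O/pyridine/4-(dimethylamino)pyridine then gives 21.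

Step 12 (ester reduction beside a free acid). The risk is partial reduction of the carboxylate. The fallback sets out from 22 and returns at 24, and masks the acid before reduction. Boc2O, 4-(dimethylamino)pyridine and t-BuOH give the tert-butyl ester F6. i-Bu2AlH (2.2 equiv, −78 °C) reduces only the methyl enoate to the tert-butyl ester allylic alcohol F7. HCl in MeOH (1.25 M, 40 °C) then removes the silyl group and converts the tert-butyl ester into the methyl ester, giving 24.

**Further compounds**
F1 | step 11 | (3R,6Z,10E,14R)-8-acetoxy-15-hydroxy-7-(methoxycarbonyl)-3,11,15-trimethyl-14-(triethylsilyloxy)hexadeca-6,10-dienoic acid | CC(C)(O)[C@H](O[Si](CC)(CC)CC)CC/C(C)=C/CC(OC(C)=O)/C(C(=O)OC)=C/CC[C@@H](C)CC(=O)O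
F2 | step 11 | methyl oxalate of the tertiary alcohol F1 | COC(=O)C(=O)OC(C)(C)[C@H](O[Si](CC)(CC)CC)CC/C(C)=C/CC(OC(C)=O)/C(C(=O)OC)=C/CC[C@@H](C)CC(=O)O
F3 | step 11 | dicaesium salt of the hemioxalate carboxylic acid from F2 | [Cs+].[Cs+].[O-]C(=O)C(=O)OC(C)(C)[C@H](O[Si](CC)(CC)CC)CC/C(C)=C/CC(OC(C)=O)/C(C(=O)OC)=C/CC[C@@H](C)CC(=O)[O-]
F4 | step 10 | (R,E)-7-bromo-8-methoxy-3-methyl-8-oxooct-6-enoic acid | COC(=O)/C(Br)=C\CC[C@@H](C)CC(=O)O
F5 | step 10 | (3R,6Z,10E,14R)-8-hydroxy-7-(methoxycarbonyl)-3,11,15-trimethyl-14-(triethylsilyloxy)hexadeca-6,10,15-trienoic acid (both C8 epimers) | C=C(C)[C@H](O[Si](CC)(CC)CC)CC/C(C)=C/CC(O)/C(C(=O)OC)=C/CC[C@@H](C)CC(=O)O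
F6 | step 12 | tert-butyl ester of 22 | CC(C)(C)OC(=O)C[C@H](C)CC[C@@H]1C(C(=O)OC)=CC[C@@H]2C(C)(C)[C@H](O[Si](CC)(CC)CC)CC[C@@]12C
F7 | step 12 | tert-butyl ester of 23 | CC(C)(C)OC(=O)C[C@H](C)CC[C@@H]1C(CO)=CC[C@@H]2C(C)(C)[C@H](O[Si](CC)(CC)CC)CC[C@@]12C
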